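The oxolane (O1, C2 bearing aryl, C3 bearing CH2OH, C4 bearing OH and arylmethyl, C5) is cut at O1–C2 and C3–C4. The cut uses the fact that O1 and the fully substituted C4 flank the single methylene C5. Once the C4 hydroxyl is disguised as vinyl, O1–C5–C4 is the oxide and the branched terminus of a π-allylpalladium zwitterion, while C2–C3–CH2OH is a cinnamaldehyde. A dual palladium/secondary-amine (3+2) annulation forms both bonds, the ring and all three stereocentres at once from O-benzylconiferyl aldehyde and a racemic 4-(arylmethyl)-4-vinyl cyclic carbonate. Afterwards the vinyl carbon is exchanged for oxygen with retention through aldehyde and Baeyer–Villiger migration.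

Key step: step 5

Remark: in all names the ring keeps the numbering O1, C2, C3, C4, C5 used above and Ar means 4-benzyloxy-3-methoxyphenyl; because no reliable model predicts which antipode of the phosphoramidite gives 4R together with the (R)-amine, the antipode written in step 5 is assumed to be the matched one (both are commercial).

Step 1
Reactants: 1 coniferyl aldehyde [(E)-3-(4-hydroxy-3-methoxyphenyl)prop-2-enal]
Product: 2 (E)-3-(4-benzyloxy-3-methoxyphenyl)prop-2-enal
Conditions: BnBr (1.1 equiv), K2CO3 (1.5 equiv), DMF, rt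
Reagents that add atoms: benzyl bromide, BrCc1ccccc1
Why: Williamson etherification of the acidic phenol takes place at oxygen under mild carbonate conditions that leave the E-enal untouched.

Step 2
Reactants: 3 (4-benzyloxy-3-methoxyphenyl)acetic acid; 4 tris(trimethylsilyloxy)ethene
Product: 8 1-(4-benzyloxy-3-methoxyphenyl)-3-hydroxypropan-2-one, via arylacetyl chloride 5 (not isolated), via bis-silylated acylation adduct 6 (not isolated), via hydroxy keto acid 7 (not isolated)
Conditions: (COCl)2, DMF (cat.), CH2Cl2, 0 °C to rt, evaporate; 4 (2.2 equiv), neat, 95 °C; dioxane/0.6 M aq HCl, 85 °C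
Reagents that add atoms: tris(trimethylsilyloxy)ethene (4), C[Si](C)(C)OC=C(O[Si](C)(C)C)O[Si](C)(C)C; oxalyl chloride, O=C(Cl)C(=O)Cl (chlorine of 5 only)
Why: The acid chloride C-acylates the glycolic-acid-derived ketene bis(silyl) acetal thermally without a Lewis acid (Wissner hydroxymethyl ketone synthesis), and aqueous acid strips the silyl groups so that the β-keto acid loses CO2 to leave the ketol, conditions that an aryl benzyl ether tolerates.

Step 3
Reactants: 8 1-(4-benzyloxy-3-methoxyphenyl)-3-hydroxypropan-2-one; 9 vinylmagnesium bromide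
Product: 10 (±)-2-[(4-benzyloxy-3-methoxyphenyl)methyl]but-3-ene-1,2-diol
Conditions: LaCl3·2LiCl (1 equiv), THF, 0 °C; 9 (3 equiv), 0 °C; aq NH4Cl
Reagents that add atoms: vinylmagnesium bromide (9), C=C[Mg]Br
Why: Grignard 1,2-addition to the chelated α-alkoxido ketone is assisted by the oxophilic lanthanum salt, which raises carbonyl electrophilicity and curbs enolisation at the benzylic position, and the tertiary centre may form as the racemate because step 5 is stereoconvergent.

Step 4
Reactants: 10 (±)-2-[(4-benzyloxy-3-methoxyphenyl)methyl]but-3-ene-1,2-diol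
Product: 12 (±)-4-[(4-benzyloxy-3-methoxyphenyl)methyl]-4-vinyl-1,3-dioxolan-2-one, via primary imidazole-1-carboxylate 11 (not isolated)
Conditions: 1,1'-carbonyldiimidazole (1.3 equiv), DMAP (10 mol %), CH2Cl2, rt
Reagents that add atoms: 1,1'-carbonyldiimidazole, O=C(n1ccnc1)n1ccnc1
Why: In this cyclic carbonate formation from a 1,2-diol the primary hydroxyl is acylated first and the tertiary hydroxyl then closes the five-membered ring by expelling imidazole, a neutral method that does not ionise the tertiary allylic alcohol.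

Step 5
Reactants: 2 (E)-3-(4-benzyloxy-3-methoxyphenyl)prop-2-enal; 12 (±)-4-[(4-benzyloxy-3-methoxyphenyl)methyl]-4-vinyl-1,3-dioxolan-2-one
Product: 13 (2R,3R,4R)-2-Ar-4-(ArCH2)-4-vinyloxolane-3-carbaldehyde (C2 aryl trans to C3 formyl; C4 vinyl cis to C2 aryl)
Conditions: 2 (1.0 equiv), 12 (1.4 equiv), Pd2(dba)3·CHCl3 (2.5 mol %), (S)-BINOL N,N-bis[(R)-1-phenylethyl]phosphoramidite (10 mol %), (R)-2-{bis[3,5-bis(trifluoromethyl)phenyl](trimethylsilyloxy)methyl}pyrrolidine (20 mol %), CH2Cl2, rt
Reagents that add atoms: none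
Why: Proposed new method: zerovalent palladium ionises the tertiary allylic C–O bond of 12 and CO2 is lost, the primary alkoxide of the resulting π-allylpalladium zwitterion adds reversibly to the β-carbon of the iminium ion made from 2 and the amine (O1–C2), the enamine so released attacks the disubstituted allyl terminus anti to the metal (C3–C4), and hydrolysis frees 13 and the amine. The closest known reaction types are the palladium-catalysed decarboxylative (3+2) annulation of 4-substituted vinylethylene carbonates with doubly activated Michael acceptors and the amine/palladium (3+2) annulation of vinylcyclopropanes with enals, so only the pairing of the oxygen-centred dipole with an iminium ion is untested. The oxolane closes in a 5-exo mode, the enamine carbon displacing palladium from an allyl unit that stays outside the ring as the vinyl group, and this is favoured kinetically over the seven-membered closure at the CH2 terminus. C2 (R) is set by the (R)-amine, whose diaryl(silyloxy)methyl group covers the Si face of the β-carbon in the E,s-trans iminium ion so that O1 arrives on the Re face; C3 (R) follows from the same shielding of the enamine and is backed by amine-mediated epimerisation to the 2,3-trans aldehyde, which does not endanger C2 because β-elimination of O1 would be the reverse of a 5-endo-trig closure; C4 (R) is set by the phosphoramidite, which selects one of the two π-allyl faces. Both enantiomers of 12 converge because these faces exchange by π–σ–π isomerisation through the unsubstituted CH2 terminus before the ring closes. The step needs conjugate rather than carbonyl addition of the alkoxide, secured by the lowered LUMO of the iminium ion and by the absence of γ-hydrogens in 2 (no dienamine path), and branched rather than linear allylation, secured by the one-carbon tether C5 between O1 and C4.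

Step 6
Reactants: 13 (2R,3R,4R)-2-Ar-4-(ArCH2)-4-vinyloxolane-3-carbaldehyde
Product: 14 [(2R,3S,4R)-2-Ar-4-(ArCH2)-4-vinyloxolan-3-yl]methanol
Conditions: NaBH4 (1 equiv), MeOH/CH2Cl2, 0 °C
Reagents that add atoms: none
Why: Borohydride reduction of the aldehyde is fast at 0 °C, leaves the alkene and the benzyl ethers alone, and freezes C3 by removing the group that made its hydrogen acidic.

Step 7
Reactants: 14 [(2R,3S,4R)-2-Ar-4-(ArCH2)-4-vinyloxolan-3-yl]methanol
Product: 15 [(2R,3S,4R)-2-Ar-4-(ArCH2)-4-vinyloxolan-3-yl]methyl acetate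
Conditions: Ac2O (1.5 equiv), pyridine, DMAP (5 mol %), CH2Cl2, rt
Reagents that add atoms: acetic anhydride, CC(=O)OC(C)=O
Why: DMAP-catalysed acylation masks the only hydroxyl group as an ester that will leave in the same methanolysis as the later formate, so the protection costs one step and no separate deprotection.

Step 8
Reactants: 15 [(2R,3S,4R)-2-Ar-4-(ArCH2)-4-vinyloxolan-3-yl]methyl acetate
Product: 17 [(2R,3S,4R)-2-Ar-4-(ArCH2)-4-formyloxolan-3-yl]methyl acetate, via vicinal diol 16 (not isolated)
Conditions: K2OsO4·2H2O (2 mol %), NaIO4 (4 equiv), 2,6-lutidine (2 equiv), dioxane/H2O, rt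
Reagents that add atoms: sodium periodate, [Na+].[O-]I(=O)(=O)=O (oxygen source, relayed by the osmium catalyst)
Why: Lemieux–Johnson cleavage (osmylation of the only alkene, then periodate scission) gives the non-enolisable aldehyde without exposing benzyl ethers and electron-rich rings to ozone, and the aldehyde is chosen as relay because a methoxy hydroperoxide derived from a monosubstituted alkene carries a hydrogen on the peroxy carbon and would dehydrate to the methyl ester on acylation instead of rearranging.

Step 9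
Reactants: 17 [(2R,3S,4R)-2-Ar-4-(ArCH2)-4-formyloxolan-3-yl]methyl acetate
Product: 18 [(2R,3S,4R)-2-Ar-4-(ArCH2)-4-(formyloxy)oxolan-3-yl]methyl acetate
Conditions: mCPBA (1.5 equiv), NaHCO3 (2 equiv), CH2Cl2, 0 °C to rt
Reagents that add atoms: 3-chloroperoxybenzoic acid, O=C(OO)c1cccc(Cl)c1
Why: In the Baeyer–Villiger oxidation of an aldehyde whose α-carbon is fully substituted the tertiary carbon migrates in preference to hydrogen and does so with retention, so the new C4–O bond takes the place of the C4–CHO bond on the face cis to the C2 aryl group.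

Step 10
Reactants: 18 [(2R,3S,4R)-2-Ar-4-(ArCH2)-4-(formyloxy)oxolan-3-yl]methyl acetate
Product: 19 (2R,3S,4R)-2-Ar-4-(ArCH2)-3-(hydroxymethyl)oxolan-4-ol
Conditions: K2CO3 (0.3 equiv), MeOH, 0 °C to rt
Reagents that add atoms: none
Why: Carbonate-catalysed transesterification with methanol removes formate and acetate together, and no centre can epimerise because neither C3 nor C4 carries an acidifying group.

Step 11
Reactants: 19 (2R,3S,4R)-2-Ar-4-(ArCH2)-3-(hydroxymethyl)oxolan-4-ol
Product: 20 (3R,4S,5R)-5-(4-hydroxy-3-methoxyphenyl)-3-[(4-hydroxy-3-methoxyphenyl)methyl]-4-(hydroxymethyl)oxolan-3-ol (2R,3S,4R in the route numbering)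
Conditions: H2 (1 atm), Pd/C (10 wt %), EtOAc/EtOH, rt, stopped after two equivalents of H2
Reagents that add atoms: none
Why: Catalytic hydrogenolysis cleaves the two aryl benzyl ethers much faster than the cyclic benzylic C2–O1 bond, so a neutral solvent and a stop at the calculated hydrogen uptake should give the target with all three centres intact.

Compound list
1 | coniferyl aldehyde, (E)-3-(4-hydroxy-3-methoxyphenyl)prop-2-enal | COc1cc(/C=C/C=O)ccc1O | starting material
2 | (E)-3-(4-benzyloxy-3-methoxyphenyl)prop-2-enal | COc1cc(/C=C/C=O)ccc1OCc1ccccc1 | intermediate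
3 | (4-benzyloxy-3-methoxyphenyl)acetic acid | COc1cc(CC(=O)O)ccc1OCc1ccccc1 | starting material
4 | tris(trimethylsilyloxy)ethene | C[Si](C)(C)OC=C(O[Si](C)(C)C)O[Si](C)(C)C | starting material
5 | (4-benzyloxy-3-methoxyphenyl)acetyl chloride (not isolated) | COc1cc(CC(=O)Cl)ccc1OCc1ccccc1 | intermediate
6 | trimethylsilyl 4-(4-benzyloxy-3-methoxyphenyl)-3-oxo-2-(trimethylsilyloxy)butanoate (racemic, not isolated) | COc1cc(CC(=O)C(O[Si](C)(C)C)C(=O)O[Si](C)(C)C)ccc1OCc1ccccc1 | intermediate
7 | 4-(4-benzyloxy-3-methoxyphenyl)-2-hydroxy-3-oxobutanoic acid (racemic, not isolated) | COc1cc(CC(=O)C(O)C(=O)O)ccc1OCc1ccccc1 | intermediate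
8 | 1-(4-benzyloxy-3-methoxyphenyl)-3-hydroxypropan-2-one | COc1cc(CC(=O)CO)ccc1OCc1ccccc1 | intermediate
9 | vinylmagnesium bromide | C=C[Mg]Br | starting material
10 | (±)-2-[(4-benzyloxy-3-methoxyphenyl)methyl]but-3-ene-1,2-diol | C=CC(O)(CO)Cc1ccc(OCc2ccccc2)c(OC)c1 | intermediate
11 | (±)-2-[(4-benzyloxy-3-methoxyphenyl)methyl]-2-hydroxybut-3-enyl imidazole-1-carboxylate (not isolated) | C=CC(O)(COC(=O)n1ccnc1)Cc1ccc(OCc2ccccc2)c(OC)c1 | intermediate
12 | (±)-4-[(4-benzyloxy-3-methoxyphenyl)methyl]-4-vinyl-1,3-dioxolan-2-one | C=CC1(Cc2ccc(OCc3ccccc3)c(OC)c2)COC(=O)O1 | intermediate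
13 | (2R,3R,4R)-2-Ar-4-(ArCH2)-4-vinyloxolane-3-carbaldehyde; aryl/formyl trans, vinyl cis to aryl | COc1cc(C[C@]2(C=C)CO[C@@H](c3ccc(OCc4ccccc4)c(OC)c3)[C@@H]2C=O)ccc1OCc1ccccc1 | intermediate
14 | [(2R,3S,4R)-2-Ar-4-(ArCH2)-4-vinyloxolan-3-yl]methanol | COc1cc(C[C@]2(C=C)CO[C@@H](c3ccc(OCc4ccccc4)c(OC)c3)[C@@H]2CO)ccc1OCc1ccccc1 | intermediate
15 | [(2R,3S,4R)-2-Ar-4-(ArCH2)-4-vinyloxolan-3-yl]methyl acetate | COc1cc(C[C@]2(C=C)CO[C@@H](c3ccc(OCc4ccccc4)c(OC)c3)[C@@H]2COC(C)=O)ccc1OCc1ccccc1 | intermediate
16 | [(2R,3S,4R)-2-Ar-4-(ArCH2)-4-(1,2-dihydroxyethyl)oxolan-3-yl]methyl acetate (side-chain carbinol epimers, not isolated) | COc1cc(C[C@]2(C(O)CO)CO[C@@H](c3ccc(OCc4ccccc4)c(OC)c3)[C@@H]2COC(C)=O)ccc1OCc1ccccc1 | intermediate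
17 | [(2R,3S,4R)-2-Ar-4-(ArCH2)-4-formyloxolan-3-yl]methyl acetate | COc1cc(C[C@]2(C=O)CO[C@@H](c3ccc(OCc4ccccc4)c(OC)c3)[C@@H]2COC(C)=O)ccc1OCc1ccccc1 | intermediate
18 | [(2R,3S,4R)-2-Ar-4-(ArCH2)-4-(formyloxy)oxolan-3-yl]methyl acetate | COc1cc(C[C@]2(OC=O)CO[C@@H](c3ccc(OCc4ccccc4)c(OC)c3)[C@@H]2COC(C)=O)ccc1OCc1ccccc1 | intermediate
19 | (2R,3S,4R)-2-Ar-4-(ArCH2)-3-(hydroxymethyl)oxolan-4-ol | COc1cc(C[C@]2(O)CO[C@@H](c3ccc(OCc4ccccc4)c(OC)c3)[C@@H]2CO)ccc1OCc1ccccc1 | intermediate
20 | (3R,4S,5R)-5-(4-hydroxy-3-methoxyphenyl)-3-[(4-hydroxy-3-methoxyphenyl)methyl]-4-(hydroxymethyl)oxolan-3-ol | COc1cc(C[C@]2(O)CO[C@@H](c3ccc(O)c(OC)c3)[C@@H]2CO)ccc1O | target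

Total step count: 11. Longest linear sequence: 10 steps (steps 2 to 11, from 3 to 20).

Steps most likely to fail

1. Step 5. The alkoxide may add to the carbonyl carbon of free 2 and be trapped by O-allylation, the amine may be N-allylated irreversibly, or facial selectivity at the allyl terminus (C4) may be poor.
The fallback uses known chemistry, sets out from 12 and comes back at 13. Commercial 4-benzyloxy-3-methoxybenzaldehyde is condensed with ethyl cyanoacetate (piperidine, EtOH, Knoevenagel) to ethyl (E)-2-cyano-3-(4-benzyloxy-3-methoxyphenyl)prop-2-enoate F1. This is a doubly activated acceptor of the class for which the palladium/phosphoramidite (3+2) annulation of 4-substituted vinylethylene carbonates is established. Its reaction with 12 (Pd2(dba)3·CHCl3, the phosphoramidite, THF) should give ethyl 2-Ar-4-(ArCH2)-3-cyano-4-vinyloxolane-3-carboxylate F2, with C2 and C4 both under ligand control. Krapcho dealkoxycarbonylation (LiCl, wet DMSO, 140 °C) and DBU equilibration should give the 2,3-trans nitrile (2R,3S,4R)-2-Ar-4-(ArCH2)-4-vinyloxolane-3-carbonitrile F3. Reduction with i-Bu2AlH (toluene, −78 °C) and mild hydrolysis then return aldehyde 13.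

2. Step 9. Hydrogen may migrate instead of C4 in the peracid adduct, the migration may be slowed by the β-oxygen O1, or the peracid may attack the electron-rich rings.
The fallback sets out from 15 and comes back at 19. Tsuji–Wacker oxidation (PdCl2, CuCl, O2, DMF/H2O) should turn the vinyl group into the methyl ketone [(2R,3S,4R)-4-acetyl-2-Ar-4-(ArCH2)oxolan-3-yl]methyl acetate F4. In its Baeyer–Villiger oxidation (mCPBA, NaHCO3, CH2Cl2) only methyl competes with the tertiary C4. This should give, with retention, the tertiary acetate [(2R,3S,4R)-4-acetoxy-2-Ar-4-(ArCH2)oxolan-3-yl]methyl acetate F5. The methanolysis of step 10 then removes both acetates and delivers 19.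

3. Step 3. The basic vinyl Grignard reagent may enolise the benzylic ketone, or the ketol may tautomerise under base before addition.
The fallback sets out from 8 and comes back at 10. The far less basic ethynylmagnesium bromide (3 equiv, THF, 0 °C) is added to 8 to give (±)-2-[(4-benzyloxy-3-methoxyphenyl)methyl]but-3-yne-1,2-diol F6. Semihydrogenation (H2, Pd/CaCO3 poisoned with Pb(OAc)2, quinoline, EtOAc; Lindlar conditions) leaves the aryl benzyl ether alone and gives 10.

Further compounds
F1 | step 5 | ethyl (E)-2-cyano-3-(4-benzyloxy-3-methoxyphenyl)prop-2-enoate | CCOC(=O)/C(C#N)=C/c1ccc(OCc2ccccc2)c(OC)c1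
F2 | step 5 | ethyl 2-Ar-4-(ArCH2)-3-cyano-4-vinyloxolane-3-carboxylate (C2 and C4 arranged as in 13; C3 left open, it is erased in the next operation) | COc1cc(C[C@]2(C=C)CO[C@@H](c3ccc(OCc4ccccc4)c(OC)c3)C2(C#N)C(=O)OCC)ccc1OCc1ccccc1
F3 | step 5 | (2R,3S,4R)-2-Ar-4-(ArCH2)-4-vinyloxolane-3-carbonitrile | COc1cc(C[C@]2(C=C)CO[C@@H](c3ccc(OCc4ccccc4)c(OC)c3)[C@@H]2C#N)ccc1OCc1ccccc1
F4 | step 9 | [(2R,3S,4R)-4-acetyl-2-Ar-4-(ArCH2)oxolan-3-yl]methyl acetate | COc1cc(C[C@]2(C(C)=O)CO[C@@H](c3ccc(OCc4ccccc4)c(OC)c3)[C@@H]2COC(C)=O)ccc1OCc1ccccc1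
F5 | step 9 | [(2R,3S,4R)-4-acetoxy-2-Ar-4-(ArCH2)oxolan-3-yl]methyl acetate | COc1cc(C[C@]2(OC(C)=O)CO[C@@H](c3ccc(OCc4ccccc4)c(OC)c3)[C@@H]2COC(C)=O)ccc1OCc1ccccc1
F6 | step 3 | (±)-2-[(4-benzyloxy-3-methoxyphenyl)methyl]but-3-yne-1,2-diol | C#CC(O)(CO)Cc1ccc(OCc2ccccc2)c(OC)c1
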